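## Structural features

The target is a drimane: a trans-fused decalin in which ring A (C1–C5, C10) is a cyclohexane with a gem-dimethyl group at C4, and ring B (C5–C10) is a cyclohexene (C7=C8) sharing the C5–C10 bond. Four stereocentres surround ring B: C5 (α-H), C6 (β-acyloxy, axial and syn to the axial 4β- and 10β-methyl groups), C9 (β-hydroxyl syn to the C10 methyl, α-carboxyl C11) and quaternary C10. C9 and C10 are vicinal fully substituted carbons, and with quaternary C4 next to C5 the C4–C5–C10–C9 array is very crowded. C8 carries the formyl carbon C12, so C12–C8–C9–C11 is a γ-aldehydo acid, and any C12 carbinol would lactonise onto C11. The fragile groups are the (2E,4E,6E)-trienoate, the secondary allylic ester at C6, the enal and the tertiary α-hydroxy acid. The real difficulty is to set the C9/C10 pair in the right relative and absolute sense together with the trans ring fusion, and then to free acid and aldehyde without touching the ester. The key step exploits that C9 bears both oxygen and carboxyl, so C9=C10 is an α-oxyacrylate dienophile, while C5=C6–C7=C8 is the dienol form of a 6-oxo-7-ene: ring B is a Diels–Alder retron, and ring A closes at the same time when C10 is tied to C5 through C1–C4.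

## Logic of the disconnections

37 ⇒ 35 (through 36). Cut: the O–allyl bond at C11 and the two O–CH3 bonds at C12. Reason: acid and aldehyde are kept masked until the end, so that no lactol or 11,12-lactone chemistry interferes earlier. Gain: the last step needs no oxidant and no strong base. Demand: allyl transfer must not ionise the C6 allylic ester, and the acetal must hydrolyse under very mild acid.

35 ⇒ 29 + 33; 33 ⇒ 30 + 31. Cut: the C6–O acyl bond, then the C2=C3 bond of the side chain. Reason: the triene enters as late as possible and never meets heat, palladium diacetate or hydride. Gain: a robust core and a one-step side chain. Demand: acylation of a hindered axial secondary alcohol in the presence of the tertiary 9-hydroxyl, without isomerising the triene.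

29 ⇒ 27 + 28. Cut (retro): the allyl ester C–O bond; O9 and the C11 acyl oxygen are rejoined through the acetal carbon. Reason: the spiro acylal is opened while only base-stable groups are present, not at the end beside the trienoate. Gain: a final deprotection under neutral conditions. Demand: an alkoxide must reach a carbonyl flanked by two quaternary carbons.

27 ⇒ 26 ⇒ 25. Cut: the C6–H bond (alcohol back to ketone), then the C7=C8 unsaturation (enone back to silyl enol ether). Reason: this exposes the cyclohexene silyl enol ether that a 2-silyloxydiene cycloaddition delivers. Gain: C6 stops being a stereocentre. Demand: α-face hydride delivery at C6 and a regio-defined dehydrogenation.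

25 ⇒ 24 (key). Cut: C5–C10 and C8–C9. Reason: both rings and the C5/C9/C10 stereocentres go back to one acyclic triene, whose only stereochemical content is an alkene geometry and one acetal carbon. Gain: two rings, two skeletal bonds, four stereocentres. Demand: face selectivity anti to tert-butyl, the carbonyl-exo (tether-anti) mode, and a geometrically pure tetrasubstituted dienophile.

24 ⇒ 23 ⇒ 21 ⇒ 18 + 19. Cut: the O–Si bond, then C7=C8 (aldol condensation). Reason: C8 and C12 arrive together, with C12 already at the aldehyde oxidation level. Gain: the diene half reduces to a methyl ketone. Demand: enolisations that touch neither the alkylidene lactone nor the acetal.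

18 ⇒ 17. Cut (functional group interchange): C6=O back to a terminal alkene. Reason: a ketone could not coexist with the enolate chemistry that builds C9 and C9=C10, whereas an alkene can. Gain: the ketone is unmasked only after all strong-base steps. Demand: an oxidation that ignores the tetrasubstituted alkene.

17 ⇒ 13 (through 14–16). Cut: the C9=C10 π bond, back to C9–H and C10–H. Reason: a ketone olefination at C10 could not distinguish methyl from chain, whereas a syn-elimination translates a C10 stereocentre into alkene geometry. Gain: the geometry problem becomes a chiral-pool stereocentre. Demand: selenium must enter anti to tert-butyl and the elimination must stay concerted.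

13 ⇒ 11 + 12; 11 ⇒ 9 ⇒ 7. Cut: the two acetal C–O bonds, then the C9–O bond. Reason: the cis acetal copies the C9 configuration onto the acetal carbon, and C9 itself comes from an auxiliary-controlled enolate hydroxylation. Gain: an unfunctionalised acyl chain. Demand: a high cis preference in the acetalisation and high facial control in the hydroxylation.

7 ⇒ 4 + 5; 4 ⇒ 1 + 2. Cut: the C4–C5 bond, then the N–acyl bond. Reason: 1 already contains C11, C9, C10 with its methyl, C1–C3 and C4 with both methyls, with C10 in the required S configuration. Gain: ten of the fifteen core carbons and the controlling stereocentre from one commercial compound. Demand: clean capture of a tertiary cation by an allyl nucleophile.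

## Other disconnections considered

Alternative 1: The cut is the single bond C8–C9 (ring B only). The precursor A2 is a ring A cyclohexane that already carries C5, C6 and C10, with a 2-oxoacetate on C10 and a γ-silyloxy enal on C5. In the forward step a nucleophilic trialkylphosphine adds to C7, the phosphonium dienolate attacks the C9 ketone through C8, and loss of the phosphine gives A1.
- In its favour: the step is redox-neutral and delivers C11 and C12 in their final oxidation states. A1 is about three operations from the target (silyl ether cleavage, acylation, ester cleavage), so on the endgame it is better than the chosen plan, which needs six steps after its key step. The α-keto ester is a strongly electrophilic acceptor.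
- Against it here: it forms one bond, one ring and one stereocentre, so C5, C6 and quaternary C10 must be set beforehand on ring A, which is likely to cost more steps than the short endgame saves. β-Substituted enals are slow donors in this reaction and C9 is neopentylic. The addition is reversible, so C9 would be set only by conformational preference. The γ-silyloxy group can be lost from the zwitterion.
- Comparison: on structure the chosen plan is stronger (two rings and C5/C9/C10 from an acyclic chain). On mechanism its C9/C10 control rests on an alkene geometry and an acetal carbon, not on a ring bias. On step economy Alternative 1 is better after the key step and worse before it. The two plans are equal in having to form the crowded C8–C9 bond.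

Alternative 2: The cut is C5–C6 and C9–C10, intermolecular. Deprotonated A4 adds A5 under a bifunctional cinchona-alkaloid base to give the lactone-bridged ring B compound A3.
- In its favour: it is catalytic and enantioselective, and it sets the vicinal C9/C10 pair in one step from two small achiral commercial compounds. On absolute control and on the step count to the C9/C10 pair it is better than the chosen plan, which spends ten steps and a stoichiometric auxiliary to reach its cycloaddition precursor.
- Against it here: A3 lacks ring A and C12. C5 is an unactivated methylene to which quaternary C4 would have to be attached with a trans ring fusion, and C8 is a plain vinylic CH that still needs formylation. The lactone bridge also forces the C6 oxygen onto the face of C11, which is the C6 epimer of the target. An inversion would be needed; it could be merged with the esterification by reaction with 33 under inverting conditions, at the risk of allylic transposition.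
- Comparison: on structure the chosen plan solves both rings, Alternative 2 one. On mechanism both are cycloadditions across C9=C10-type carbons, with catalyst control in Alternative 2 and auxiliary control in the chosen plan. On step economy Alternative 2 is better up to the key step and clearly worse after it.

Alternative 3: The cut is C4–C5 and C9–C10. The acyclic polyene A7 is protonated at C3 by a chiral Lewis-acid-assisted Brønsted acid, a chair–chair cascade closes rings A and B and ends on the C8=C9 dioxole, and hydrolysis gives A6.
- In its favour: the topological gain equals that of the chosen plan (two rings, two bonds, C5/C9/C10). It is better in that A7 is achiral, linear and quickly assembled, and the gem-dimethyl group and the trans fusion follow directly from the folding under catalyst control.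
- Against it here: the terminating dioxole is tetrasubstituted and deactivated by the ester, and it must form quaternary C9 next to the nascent quaternary C10. It is acid-labile under the conditions that start the cascade. Enantioselection in protonating a terminal trisubstituted alkene is substrate dependent. A6 lacks C12 and the C6 oxygen, so a C8 homologation and an allylic oxidation at C6 with later stereoselective reduction would follow, a longer and less selective endgame than the six steps of the chosen plan.
- Comparison: equal on rings and stereocentres formed, better on precursor simplicity, worse on the certainty of the termination and on the steps after the key step.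

Key step: step 11

Remarks on the chemistry (drimane numbering throughout: C11 on C9, C12 on C8; α is the face of H5, β the face of the C10 methyl):
- C12 is carried as a dimethyl acetal at the aldehyde oxidation level, not as a protected carbinol, so that no free C12 carbinol ever sits next to the C11 acyl group and no oxidant is needed once the triene is present.
- An (E)-alkylidene with an (S)-acetal carbon, attacked anti to tert-butyl with the lactone carbonyl exo, leads to 5S,9R,10S as the target requires.
- The open γ-aldehydo acid is taken as the target; its lactol tautomer, if populated, is the same compound.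

Step 1
Reactants: 1 (S)-citronellic acid [(3S)-3,7-dimethyloct-6-enoic acid]; 2 (S)-4-benzyl-1,3-oxazolidin-2-one
Product: 4 (4S)-4-benzyl-3-[(3S)-3,7-dimethyloct-6-enoyl]-1,3-oxazolidin-2-one, via mixed pivalic anhydride 3 (not isolated)
Conditions: PivCl, Et3N, THF, −20 °C; then LiCl, 2, −20 °C → rt
Reagents that add atoms: none
Why: Mixed-anhydride N-acylation (Evans auxiliary attachment): the oxazolidinone nitrogen attacks the less hindered citronelloyl carbonyl of 3; the C3 stereocentre (future C10) is β to the carbonyl and cannot epimerise.

Step 2
Reactants: 4 (4S)-4-benzyl-3-[(3S)-3,7-dimethyloct-6-enoyl]-1,3-oxazolidin-2-one; 5 allyltrimethylsilane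
Product: 7 (4S)-4-benzyl-3-[(3S)-3,7,7-trimethyldec-9-enoyl]-1,3-oxazolidin-2-one, via tertiary chloride 6 (not isolated)
Conditions: HCl (g), CH2Cl2, 0 °C; N2 purge; then 5, TiCl4, CH2Cl2, −78 °C
Reagents that add atoms: none
Why: Markovnikov hydrochlorination gives the tertiary chloride 6; TiCl4 ionises it and the allylsilane captures the tertiary cation at its γ-carbon (Hosomi–Sakurai-type tert-alkylation), creating quaternary C4 and the C4–C5 bond. The terminal alkene is a latent C6 ketone that is inert to the enolate chemistry of steps 3 and 6.

Step 3
Reactants: 7 (4S)-4-benzyl-3-[(3S)-3,7,7-trimethyldec-9-enoyl]-1,3-oxazolidin-2-one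
Product: 9 (4S)-4-benzyl-3-[(2S,3S)-2-hydroxy-3,7,7-trimethyldec-9-enoyl]-1,3-oxazolidin-2-one, via sodium Z-enolate 8 (not isolated)
Conditions: NaN(SiMe3)2, THF, −78 °C; 2-(benzenesulfonyl)-3-phenyloxaziridine, −78 °C; AcOH
Reagents that add atoms: 2-(benzenesulfonyl)-3-phenyloxaziridine, O=S(=O)(c1ccccc1)N1OC1c1ccccc1
Why: Evans asymmetric enolate hydroxylation: the chelated (Z)-sodium enolate 8 takes oxygen from the oxaziridine on the face opposite the benzyl group, which sets the future C9 as S; the neighbouring C3 centre only modulates the auxiliary control.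

Step 4
Reactants: 9 (4S)-4-benzyl-3-[(2S,3S)-2-hydroxy-3,7,7-trimethyldec-9-enoyl]-1,3-oxazolidin-2-one
Product: 11 (2S,3S)-2-hydroxy-3,7,7-trimethyldec-9-enoic acid, via lithium percarboxylate 10 (not isolated)
Conditions: LiOH, 30% H2O2, THF–H2O, 0 °C; aq. Na2SO3; then HCl to pH 2
Reagents that add atoms: hydrogen peroxide, OO
Why: Hydroperoxide-mediated imide cleavage: LiOOH attacks the exocyclic carbonyl selectively and sulfite reduces the percarboxylate 10 before acidification, so the terminal alkene is not epoxidised and the α-hydroxy centre is not epimerised; the auxiliary 2 is recovered.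

Step 5
Reactants: 11 (2S,3S)-2-hydroxy-3,7,7-trimethyldec-9-enoic acid; 12 pivalaldehyde
Product: 13 (2S,5S)-2-tert-butyl-5-[(2S)-6,6-dimethylnon-8-en-2-yl]-1,3-dioxolan-4-one (cis)
Conditions: 12, p-TsOH·H2O (cat.), H2SO4 (cat.), pentane, reflux, Dean–Stark
Reagents that add atoms: none
Why: Acid-catalysed acetalisation under equilibrating conditions (Seebach dioxolanone formation) favours the cis-2,5-disubstituted ring, so the S centre at C9 writes an S acetal carbon that keeps the absolute information after C9 is planarised; the minor trans isomer must be removed because it would lead into a diastereomeric series.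

Step 6
Reactants: 13 (2S,5S)-2-tert-butyl-5-[(2S)-6,6-dimethylnon-8-en-2-yl]-1,3-dioxolan-4-one
Product: 17 (2S,5E)-2-tert-butyl-5-(6,6-dimethylnon-8-en-2-ylidene)-1,3-dioxolan-4-one, via lithium enolate 14 (not isolated), via phenylselanyl dioxolanone 15 (not isolated), via selenoxide 16 (not isolated)
Conditions: LiN(i-Pr)2, THF, −78 °C; PhSeBr, −78 °C; then 30% H2O2, pyridine, CH2Cl2, 0 °C → rt
Reagents that add atoms: none
Why: Enolate selenenylation followed by selenoxide syn-elimination: the lithium enolate 14 is attacked by PhSeBr anti to the tert-butyl group, and the selenoxide 16 can only eliminate through the single β-hydrogen at C10 in a concerted syn fashion. With C10 = S this places the methyl cis to the ring oxygen and the chain cis to the carbonyl, which is the 5E tetrasubstituted alkene, so the chiral-pool centre is traded for alkene geometry.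

Step 7
Reactants: 17 (2S,5E)-2-tert-butyl-5-(6,6-dimethylnon-8-en-2-ylidene)-1,3-dioxolan-4-one
Product: 18 (2S,5E)-2-tert-butyl-5-(6,6-dimethyl-8-oxononan-2-ylidene)-1,3-dioxolan-4-one
Conditions: PdCl2 (10 mol%), CuCl, O2 (1 atm), DMF–H2O (7:1), rt
Reagents that add atoms: water, O
Why: Tsuji–Wacker oxidation: the monosubstituted alkene is hydroxypalladated with Markovnikov selectivity and gives the methyl ketone (C6=O, C7H3); the tetrasubstituted electron-poor alkylidene does not coordinate divalent palladium and the acylal tolerates the mildly acidic medium.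

Step 8
Reactants: 18 (2S,5E)-2-tert-butyl-5-(6,6-dimethyl-8-oxononan-2-ylidene)-1,3-dioxolan-4-one; 19 2,2-dimethoxyacetaldehyde (anhydrous)
Product: 21 (2S,5E)-2-tert-butyl-5-(10-hydroxy-11,11-dimethoxy-6,6-dimethyl-8-oxoundecan-2-ylidene)-1,3-dioxolan-4-one (both carbinol epimers), via boron enolate 20 (not isolated)
Conditions: n-Bu2BOTf, i-Pr2NEt, CH2Cl2, −78 °C; 19, −78 → 0 °C; pH 7 buffer, MeOH, 30% H2O2, 0 °C
Reagents that add atoms: none
Why: Boron-mediated aldol addition: soft enolisation takes the methyl side (the C5 methylene is neopentylic), and the amine is too weak a base to deprotonate the γ-positions of the alkylidene lactone, so its geometry is safe; 19 cannot enolise. The new carbinol centre is unselective and irrelevant because it is eliminated in step 9.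

Step 9
Reactants: 21 (2S,5E)-2-tert-butyl-5-(10-hydroxy-11,11-dimethoxy-6,6-dimethyl-8-oxoundecan-2-ylidene)-1,3-dioxolan-4-one
Product: 23 (2S,5E)-2-tert-butyl-5-[(9E)-11,11-dimethoxy-6,6-dimethyl-8-oxoundec-9-en-2-ylidene]-1,3-dioxolan-4-one, via β-mesyloxy ketone 22 (not isolated)
Conditions: MsCl, Et3N, CH2Cl2, 0 °C → rt
Reagents that add atoms: none
Why: Mesylation and E1cB elimination of the β-mesyloxy ketone give the conjugated (E)-enone under thermodynamic control; Et3N is the only base, so the acetal, the acylal and the alkylidene are untouched.

Step 10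
Reactants: 23 (2S,5E)-2-tert-butyl-5-[(9E)-11,11-dimethoxy-6,6-dimethyl-8-oxoundec-9-en-2-ylidene]-1,3-dioxolan-4-one
Product: 24 (2S,5E)-2-tert-butyl-5-[(7Z,9E)-8-(tert-butyldimethylsilyloxy)-11,11-dimethoxy-6,6-dimethylundeca-7,9-dien-2-ylidene]-1,3-dioxolan-4-one
Conditions: TBSOTf, Et3N, CH2Cl2, −78 → −20 °C
Reagents that add atoms: tert-butyldimethylsilyl triflate, CC(C)(C)[Si](C)(C)OS(=O)(=O)C(F)(F)F
Why: Soft enolisation (silyl triflate and amine) of the enone at its only α′-methylene gives the cross-conjugated 2-silyloxydiene; the Z enol ether (C4 trans to C7) is favoured because quaternary C4 avoids the vinyl group, and this geometry places C4 on the outside of the s-cis diene. Low temperature and excess amine keep the dimethyl acetal and the conjugated lactone from reacting with the silyl triflate; 24 is used without chromatography.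

Step 11
Reactants: 24 (2S,5E)-2-tert-butyl-5-[(7Z,9E)-8-(tert-butyldimethylsilyloxy)-11,11-dimethoxy-6,6-dimethylundeca-7,9-dien-2-ylidene]-1,3-dioxolan-4-one
Product: 25 (S)-2,2-dimethylpropylidene acylal of 9β-hydroxy-12,12-dimethoxy-6-(tert-butyldimethylsilyloxy)drim-6-en-11-oic acid (trans-decalin with 5α-H, 8α-H and 10β-CH3; C9 is the spiro carbon of the dioxolanone, ring oxygen β, C11=O α)
Conditions: PhMe (0.01 M), BHT (cat.), sealed tube (base-washed glass), 190 °C
Reagents that add atoms: none
Why: Thermal intramolecular Diels–Alder reaction of a 1,7,9-decatriene: a concerted but asynchronous [4+2] in which the nucleophilic C5 terminus of the 2-silyloxydiene bonds first to C10 (β to the lactone carbonyl) and C8 then closes onto C9; the closest known reaction types are the thermal cyclisation of decatrienes and the face-selective cycloadditions of 5-alkylidene-2-tert-butyl-1,3-dioxolan-4-ones. Ring A is closed in the fused (type 1) mode as the six-membered ring formed by the C5–C10 bond over the C1–C4 tether, helped by the gem-dimethyl group at C4; ring B is the cyclohexene of the cycloaddition itself (C5–C10 plus C8–C9). C9 is controlled by the S acetal carbon: the diene should add to the dienophile face opposite the tert-butyl group, so C8 ends anti to it. C10 is controlled by the E geometry of the alkylidene, which suprafacial addition translates into methyl syn to the C9 oxygen. C5 is controlled by the tether-anti transition state with the lactone carbonyl exo and the ring oxygen endo (the mode these dienophiles are known to prefer), which puts H5 trans to the C10 methyl and gives the trans-decalin. C8 follows from the E geometry of C7=C8 (dimethoxymethyl β) and is removed in step 12. The step therefore needs π-facial selectivity, secured by the tert-butyl acetal, and exo selectivity, secured by the tether and the dienophile; regiochemistry is fixed by the tether and reinforced by the matched polarisation. High dilution, a radical inhibitor and base-washed glass protect the silyl enol ether and the acetal during the long heating.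

Step 12
Reactants: 25 (S)-2,2-dimethylpropylidene acylal of 9β-hydroxy-12,12-dimethoxy-6-(tert-butyldimethylsilyloxy)drim-6-en-11-oic acid
Product: 26 (S)-2,2-dimethylpropylidene acylal of 9β-hydroxy-12,12-dimethoxy-6-oxodrim-7-en-11-oic acid
Conditions: Pd(OAc)2 (1.1 equiv), MeCN, rt → 40 °C
Reagents that add atoms: none
Why: Saegusa–Ito oxidation: Pd(OAc)2 converts the silyl enol ether into a C7-bound enolate of divalent palladium, and β-hydride elimination of H8 (the only β-hydrogen) gives the 6-oxo-7-ene and removes the temporary C8 centre.

Step 13
Reactants: 26 (S)-2,2-dimethylpropylidene acylal of 9β-hydroxy-12,12-dimethoxy-6-oxodrim-7-en-11-oic acid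
Product: 27 (S)-2,2-dimethylpropylidene acylal of 6β,9β-dihydroxy-12,12-dimethoxydrim-7-en-11-oic acid
Conditions: NaBH4, CeCl3·7H2O, MeOH, −78 → −40 °C
Reagents that add atoms: none
Why: Luche 1,2-reduction: the β-face of C6 is blocked by the two syn-axial methyl groups (4β and 10β), so hydride should be delivered from the α-face to give the axial 6β-alcohol (6R); CeCl3 suppresses conjugate reduction and MeOH can only exchange the dimethyl acetal with itself.

Step 14
Reactants: 27 (S)-2,2-dimethylpropylidene acylal of 6β,9β-dihydroxy-12,12-dimethoxydrim-7-en-11-oic acid; 28 allyl alcohol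
Product: 29 allyl 6β,9β-dihydroxy-12,12-dimethoxydrim-7-en-11-oate
Conditions: 28 (solvent), THF, NaH (0.3 equiv), 0 → 40 °C; aq. NH4Cl
Reagents that add atoms: none
Why: Base-catalysed alcoholysis of the acylal (transesterification): allyloxide adds to the lactone carbonyl, the ring oxygen leaves as a hemiacetal alkoxide that expels pivalaldehyde, and the 9β-hydroxyl is freed in the same step. It is done here because only base-stable groups are present; the 6β-hydroxyl and C11 lie on opposite faces, so no lactone can form.

Step 15
Reactants: 30 (2E,4E)-hexa-2,4-dienal; 31 malonic acid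
Product: 33 (2E,4E,6E)-octa-2,4,6-trienoic acid, via dienylidenemalonic acid 32 (not isolated)
Conditions: 31, pyridine, piperidine (cat.), 90 °C
Reagents that add atoms: none
Why: Knoevenagel–Doebner condensation: the alkylidene malonic acid 32 decarboxylates in pyridine to the (2E)-acid, and the existing E,E-diene is untouched.

Step 16
Reactants: 33 (2E,4E,6E)-octa-2,4,6-trienoic acid; 29 allyl 6β,9β-dihydroxy-12,12-dimethoxydrim-7-en-11-oate
Product: 35 allyl 9β-hydroxy-12,12-dimethoxy-6β-[(2E,4E,6E)-octa-2,4,6-trienoyloxy]drim-7-en-11-oate, via trichlorobenzoic mixed anhydride 34 (not isolated)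
Conditions: 33, 2,4,6-trichlorobenzoyl chloride, Et3N, PhMe, rt; then 29, DMAP, PhMe, rt → 40 °C
Reagents that add atoms: none
Why: Yamaguchi esterification: the mixed anhydride 34 acylates, through the N-acylpyridinium, the secondary allylic 6β-hydroxyl; the tertiary 9β-hydroxyl flanked by two quaternary carbons is far less reactive, and the neutral non-oxidising conditions preserve the all-E triene.

Step 17
Reactants: 35 allyl 9β-hydroxy-12,12-dimethoxy-6β-[(2E,4E,6E)-octa-2,4,6-trienoyloxy]drim-7-en-11-oate
Product: 37 9β-hydroxy-12-oxo-6β-[(2E,4E,6E)-octa-2,4,6-trienoyloxy]drim-7-en-11-oic acid (5S,6R,9R,10S; the target), via carboxylic acid acetal 36 (not isolated)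
Conditions: Pd(PPh3)4 (5 mol%), PhNHMe, THF, rt; then 0.5 M aq. HCl, THF, 0 °C
Reagents that add atoms: water, O
Why: Tsuji–Trost deallylation then acetal hydrolysis: zerovalent palladium ionises the unhindered primary allyl ester and N-methylaniline traps the allyl fragment, while the crowded secondary trienoate at C6 is not ionised; dilute acid then hydrolyses the allylic dimethyl acetal to the enal. No oxidant, strong base or free C12 carbinol is involved, so the triene and the C6 ester should survive.

Compound list

1 | (S)-citronellic acid, (3S)-3,7-dimethyloct-6-enoic acid | C[C@@H](CCC=C(C)C)CC(=O)O | starting material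
2 | (S)-4-benzyl-1,3-oxazolidin-2-one | O=C1OC[C@H](Cc2ccccc2)N1 | starting material
3 | (3S)-3,7-dimethyloct-6-enoic pivalic anhydride | C[C@@H](CCC=C(C)C)CC(=O)OC(=O)C(C)(C)C | intermediate (not isolated)
4 | (4S)-4-benzyl-3-[(3S)-3,7-dimethyloct-6-enoyl]-1,3-oxazolidin-2-one | C[C@@H](CCC=C(C)C)CC(=O)N1[C@@H](Cc2ccccc2)COC1=O | intermediate
5 | allyltrimethylsilane | C=CC[Si](C)(C)C | starting material
6 | (4S)-4-benzyl-3-[(3S)-7-chloro-3,7-dimethyloctanoyl]-1,3-oxazolidin-2-one | C[C@@H](CCCC(C)(C)Cl)CC(=O)N1[C@@H](Cc2ccccc2)COC1=O | intermediate (not isolated)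
7 | (4S)-4-benzyl-3-[(3S)-3,7,7-trimethyldec-9-enoyl]-1,3-oxazolidin-2-one | C[C@@H](CCCC(C)(C)CC=C)CC(=O)N1[C@@H](Cc2ccccc2)COC1=O | intermediate
8 | sodium (Z)-enolate of 7 | C[C@@H](CCCC(C)(C)CC=C)/C=C(\[O-])N1[C@@H](Cc2ccccc2)COC1=O.[Na+] | intermediate (not isolated)
9 | (4S)-4-benzyl-3-[(2S,3S)-2-hydroxy-3,7,7-trimethyldec-9-enoyl]-1,3-oxazolidin-2-one | C[C@@H](CCCC(C)(C)CC=C)[C@H](O)C(=O)N1[C@@H](Cc2ccccc2)COC1=O | intermediate
10 | lithium (2S,3S)-2-hydroxy-3,7,7-trimethyldec-9-eneperoxoate | C[C@@H](CCCC(C)(C)CC=C)[C@H](O)C(=O)O[O-].[Li+] | intermediate (not isolated)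
11 | (2S,3S)-2-hydroxy-3,7,7-trimethyldec-9-enoic acid | C[C@@H](CCCC(C)(C)CC=C)[C@H](O)C(=O)O | intermediate
12 | pivalaldehyde | CC(C)(C)C=O | starting material
13 | (2S,5S)-2-tert-butyl-5-[(2S)-6,6-dimethylnon-8-en-2-yl]-1,3-dioxolan-4-one | C[C@@H](CCCC(C)(C)CC=C)[C@@H]1O[C@H](C(C)(C)C)OC1=O | intermediate
14 | lithium enolate of 13 | C[C@@H](CCCC(C)(C)CC=C)C1=C([O-])O[C@@H](C(C)(C)C)O1.[Li+] | intermediate (not isolated)
15 | (2R,5R)-2-tert-butyl-5-[(2S)-6,6-dimethylnon-8-en-2-yl]-5-(phenylselanyl)-1,3-dioxolan-4-one | C[C@@H](CCCC(C)(C)CC=C)[C@]1([Se]c2ccccc2)O[C@H](C(C)(C)C)OC1=O | intermediate (not isolated)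
16 | Se-oxide of 15 | C[C@@H](CCCC(C)(C)CC=C)[C@]1([Se](=O)c2ccccc2)O[C@H](C(C)(C)C)OC1=O | intermediate (not isolated)
17 | (2S,5E)-2-tert-butyl-5-(6,6-dimethylnon-8-en-2-ylidene)-1,3-dioxolan-4-one | C/C(CCCC(C)(C)CC=C)=C1\O[C@H](C(C)(C)C)OC1=O | intermediate
18 | (2S,5E)-2-tert-butyl-5-(6,6-dimethyl-8-oxononan-2-ylidene)-1,3-dioxolan-4-one | C/C(CCCC(C)(C)CC(C)=O)=C1\O[C@H](C(C)(C)C)OC1=O | intermediate
19 | 2,2-dimethoxyacetaldehyde | COC(OC)C=O | starting material
20 | di-n-butylboron enolate of 18 (methyl side) | C/C(CCCC(C)(C)CC(=C)OB(CCCC)CCCC)=C1\O[C@H](C(C)(C)C)OC1=O | intermediate (not isolated)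
21 | (2S,5E)-2-tert-butyl-5-(10-hydroxy-11,11-dimethoxy-6,6-dimethyl-8-oxoundecan-2-ylidene)-1,3-dioxolan-4-one | C/C(CCCC(C)(C)CC(=O)CC(O)C(OC)OC)=C1\O[C@H](C(C)(C)C)OC1=O | intermediate
22 | methanesulfonate of 21 | C/C(CCCC(C)(C)CC(=O)CC(OS(C)(=O)=O)C(OC)OC)=C1\O[C@H](C(C)(C)C)OC1=O | intermediate (not isolated)
23 | (2S,5E)-2-tert-butyl-5-[(9E)-11,11-dimethoxy-6,6-dimethyl-8-oxoundec-9-en-2-ylidene]-1,3-dioxolan-4-one | C/C(CCCC(C)(C)CC(=O)/C=C/C(OC)OC)=C1\O[C@H](C(C)(C)C)OC1=O | intermediate
24 | (2S,5E)-2-tert-butyl-5-[(7Z,9E)-8-(tert-butyldimethylsilyloxy)-11,11-dimethoxy-6,6-dimethylundeca-7,9-dien-2-ylidene]-1,3-dioxolan-4-one | C/C(CCCC(C)(C)/C=C(O[Si](C)(C)C(C)(C)C)/C=C/C(OC)OC)=C1\O[C@H](C(C)(C)C)OC1=O | intermediate (key-step precursor)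
25 | (S)-2,2-dimethylpropylidene acylal of 9β-hydroxy-12,12-dimethoxy-6-(tert-butyldimethylsilyloxy)drim-6-en-11-oic acid | C1(O[Si](C)(C)C(C)(C)C)=C[C@H](C(OC)OC)[C@@](O3)(C(=O)O[C@H]3C(C)(C)C)[C@@]4(C)CCCC(C)(C)[C@H]14 | intermediate (key-step product)
26 | (S)-2,2-dimethylpropylidene acylal of 9β-hydroxy-12,12-dimethoxy-6-oxodrim-7-en-11-oic acid | C1(=O)C=C(C(OC)OC)[C@@](O3)(C(=O)O[C@H]3C(C)(C)C)[C@@]4(C)CCCC(C)(C)[C@H]14 | intermediate
27 | (S)-2,2-dimethylpropylidene acylal of 6β,9β-dihydroxy-12,12-dimethoxydrim-7-en-11-oic acid | O[C@@H]1C=C(C(OC)OC)[C@@](O3)(C(=O)O[C@H]3C(C)(C)C)[C@@]4(C)CCCC(C)(C)[C@H]14 | intermediate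
28 | allyl alcohol | C=CCO | starting material
29 | allyl 6β,9β-dihydroxy-12,12-dimethoxydrim-7-en-11-oate | O[C@@H]1C=C(C(OC)OC)[C@@](O)(C(=O)OCC=C)[C@@]2(C)CCCC(C)(C)[C@H]12 | intermediate
30 | (2E,4E)-hexa-2,4-dienal | C/C=C/C=C/C=O | starting material
31 | malonic acid | OC(=O)CC(=O)O | starting material
32 | 2-[(2E,4E)-hexa-2,4-dien-1-ylidene]malonic acid | C/C=C/C=C/C=C(C(=O)O)C(=O)O | intermediate (not isolated)
33 | (2E,4E,6E)-octa-2,4,6-trienoic acid | C/C=C/C=C/C=C/C(=O)O | intermediate
34 | (2E,4E,6E)-octa-2,4,6-trienoic 2,4,6-trichlorobenzoic anhydride | C/C=C/C=C/C=C/C(=O)OC(=O)c1c(Cl)cc(Cl)cc1Cl | intermediate (not isolated)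
35 | allyl 9β-hydroxy-12,12-dimethoxy-6β-[(2E,4E,6E)-octa-2,4,6-trienoyloxy]drim-7-en-11-oate | C/C=C/C=C/C=C/C(=O)O[C@@H]1C=C(C(OC)OC)[C@@](O)(C(=O)OCC=C)[C@@]2(C)CCCC(C)(C)[C@H]12 | intermediate
36 | 9β-hydroxy-12,12-dimethoxy-6β-[(2E,4E,6E)-octa-2,4,6-trienoyloxy]drim-7-en-11-oic acid | C/C=C/C=C/C=C/C(=O)O[C@@H]1C=C(C(OC)OC)[C@@](O)(C(=O)O)[C@@]2(C)CCCC(C)(C)[C@H]12 | intermediate (not isolated)
37 | 9β-hydroxy-12-oxo-6β-[(2E,4E,6E)-octa-2,4,6-trienoyloxy]drim-7-en-11-oic acid, (5S,6R,9R,10S) | C/C=C/C=C/C=C/C(=O)O[C@@H]1C=C(C=O)[C@@](O)(C(=O)O)[C@@]2(C)CCCC(C)(C)[C@H]12 | target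

Total step count: 17. Longest linear sequence: 16 (steps 1–14, 16, 17); step 15 is the one-step side-chain branch.

Least certain steps

Step 11 (key step). The most likely failure is a cycloaddition too slow for the substrate's thermal lifetime. A tetrasubstituted dienophile must form the C5–C10 bond between two carbons that both adjoin quaternary centres, and the silyl enol ether may be lost or the alkylidene may isomerise before ring closure. The second risk is leakage into the tether-syn (carbonyl-endo) mode, giving the cis-fused isomer. Fallback, from 23 back to the route at 26: the enone 23 is treated with LiN(SiMe3)2 in THF (−78 → 0 °C) to trigger an anionic intramolecular double Michael addition. The cross-conjugated enolate adds through C5 to C10, and the resulting dioxolanone enolate closes onto C8 anti to the tert-butyl group. Protonation gives the saturated ketone, the (S)-2,2-dimethylpropylidene acylal of 9β-hydroxy-12,12-dimethoxy-6-oxodriman-11-oic acid F1, whose C5 centre can equilibrate to the trans fusion. Dehydrogenation of F1 with IBX (DMSO, 65 °C) can only occur towards C7–C8 and gives 26.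

Step 6. The most likely failure is erosion of alkene geometry, either by incomplete facial selectivity in the selenenylation or by ionisation of the α-oxygenated selenoxide before the concerted syn-elimination. Either gives E/Z mixtures and, after step 11, the wrong C9/C10 relationship. Fallback, from 13 back at 17: stereospecific control is given up for separation and recycling. The elimination product is chromatographed, and the geometric isomer (2S,5Z)-2-tert-butyl-5-(6,6-dimethylnon-8-en-2-ylidene)-1,3-dioxolan-4-one F2 is returned to a photostationary E/Z mixture by triplet-sensitised irradiation (benzophenone, hν, PhH). The mixture is separated again and the E isomer joins the route as 17.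

Step 14. The most likely failure is lack of acyl substitution, because the lactone carbonyl is flanked by quaternary C9 and C10 and shielded by the tert-butyl group; forcing conditions would then start to degrade the allylic alcohol. Fallback, from 27 back at 29: the ester is made by carboxylate alkylation. Saponification with LiOH (THF–MeOH–H2O, 40 °C) uses the smaller hydroxide and gives 6β,9β-dihydroxy-12,12-dimethoxydrim-7-en-11-oic acid F3. O-Alkylation of its caesium salt with allyl bromide (Cs2CO3, DMF) does not involve the hindered carbonyl and gives 29.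

Step 16. The most likely failure is sluggish acylation of the axial 6β-hydroxyl (syn-diaxial to two methyl groups), which gives the activated trienoyl donor time to deconjugate or isomerise. Fallback, from 29 back at 35: the triene is built on the ester. The small diethylphosphonoacetic acid is coupled (diisopropylcarbodiimide, DMAP) to give allyl 6β-[(diethoxyphosphoryl)acetoxy]-9β-hydroxy-12,12-dimethoxydrim-7-en-11-oate F4. A Masamune–Roush Horner–Wadsworth–Emmons reaction of F4 with 30 (LiCl, i-Pr2NEt, MeCN) then forms the 2E double bond and gives 35.

Step 2. The most likely failure is diversion of the tertiary cation (elimination, hydride shift, arylation of the benzyl group) or stalling because TiCl4 is sequestered by the imide. Fallback, from 4 back at 7: a radical replaces the cation. Hydrobromination (HBr, CH2Cl2, 0 °C) gives (4S)-4-benzyl-3-[(3S)-7-bromo-3,7-dimethyloctanoyl]-1,3-oxazolidin-2-one F5. Keck radical allylation of F5 with allyltributylstannane (CH2=CHCH2SnBu3, AIBN, PhH, 80 °C) gives 7.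

Further compounds

F1 | step 11 | (S)-2,2-dimethylpropylidene acylal of 9β-hydroxy-12,12-dimethoxy-6-oxodriman-11-oic acid (8α-H) | O=C1C[C@H](C(OC)OC)[C@@](O3)(C(=O)O[C@H]3C(C)(C)C)[C@@]4(C)CCCC(C)(C)[C@H]14
F2 | step 6 | (2S,5Z)-2-tert-butyl-5-(6,6-dimethylnon-8-en-2-ylidene)-1,3-dioxolan-4-one | C/C(CCCC(C)(C)CC=C)=C1/O[C@H](C(C)(C)C)OC1=O
F3 | step 14 | 6β,9β-dihydroxy-12,12-dimethoxydrim-7-en-11-oic acid | O[C@@H]1C=C(C(OC)OC)[C@@](O)(C(=O)O)[C@@]2(C)CCCC(C)(C)[C@H]12
F4 | step 16 | allyl 6β-[(diethoxyphosphoryl)acetoxy]-9β-hydroxy-12,12-dimethoxydrim-7-en-11-oate | CCOP(=O)(OCC)CC(=O)O[C@@H]1C=C(C(OC)OC)[C@@](O)(C(=O)OCC=C)[C@@]2(C)CCCC(C)(C)[C@H]12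
F5 | step 2 | (4S)-4-benzyl-3-[(3S)-7-bromo-3,7-dimethyloctanoyl]-1,3-oxazolidin-2-one | C[C@@H](CCCC(C)(C)Br)CC(=O)N1[C@@H](Cc2ccccc2)COC1=O
A1 | alternative 1 | 2-(trimethylsilyl)ethyl 6β-(tert-butyldimethylsilyloxy)-9β-hydroxy-12-oxodrim-7-en-11-oate | O=CC1=C[C@@H](O[Si](C)(C)C(C)(C)C)[C@H]2C(C)(C)CCC[C@]2(C)[C@]1(O)C(=O)OCC[Si](C)(C)C
A2 | alternative 1 | 2-(trimethylsilyl)ethyl 2-oxoacetate on C10 of a ring A cyclohexane bearing the (E)-4-oxo-1-(tert-butyldimethylsilyloxy)but-2-enyl chain on C5 | O=C/C=C/[C@@H](O[Si](C)(C)C(C)(C)C)[C@H]1C(C)(C)CCC[C@]1(C)C(=O)C(=O)OCC[Si](C)(C)C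
A3 | alternative 2 | 4-hydroxy-5-methyl-3-oxo-2-oxabicyclo[2.2.2]oct-7-ene-5-carbaldehyde | O=C1O[C@H]2C=C[C@]1(O)[C@@](C)(C=O)C2
A4 | alternative 2 | 3-hydroxy-2H-pyran-2-one | O=c1occcc1O
A5 | alternative 2 | methacrolein | CC(=C)C=O
A6 | alternative 3 | 2-(trimethylsilyl)ethyl 9β-hydroxy-8-oxo-12-nordriman-11-oate | C1CC(=O)[C@@](O)(C(=O)OCC[Si](C)(C)C)[C@@]2(C)CCCC(C)(C)[C@H]12
A7 | alternative 3 | 2-(trimethylsilyl)ethyl 5-[(3E)-4,8-dimethylnona-3,7-dien-1-yl]-2,2-dimethyl-1,3-dioxole-4-carboxylate | CC(C)=CCC/C(C)=C/CCC1=C(C(=O)OCC[Si](C)(C)C)OC(C)(C)O1
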